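**Retrosynthetic overview**
1. Feature (labdane numbering: C4 gem-dimethyl, C5–H and C10–CH3 at the ring fusion, side chain C11–C17 on C9): ring B, C5–C6–C7–C8=C9–C10, is a cyclohexene whose C8=C9 alkene sits next to the quaternary fusion carbon C10. With an acyl group added at C6 this is a Diels–Alder retron.
2. Key disconnection C5–C10 and C6–C7: intramolecular Diels–Alder reaction of a (2E,8E)-trienoyl (S)-4-benzyloxazolidinone (diene C7=C8–C9=C10, dienophile C5=C6, tether C1–C4). The C6 acyl group is then excised by hydroperoxide cleavage and Barton decarboxylation.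
3. Trienimide: C5=C6 by Horner–Wadsworth–Emmons olefination of a neopentyl aldehyde (from a nitrile); isopropenyl C8=C7 from a methyl ketone made by Weinreb opening of an (E)-alkylidene butyrolactone; C1–C10 by Negishi coupling of the (E)-enol triflate of 2-acetylbutyrolactone.
4. Side chain from the C9 two-carbon arm: C12–C13 by acetylide alkylation, C13–CH3 and C14–I by carboalumination–iodination, C14–C15 by Suzuki coupling with an (R)-vinylboronate from the (S)-Roche ester (C17), then CH2OH to CO2CH3.
5. Ring order: rings A and B close together in step 12; no ring is formed before or after.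

Key step: step 12

Remark: the tether terminus is carried as a nitrile (from isobutyronitrile) instead of an ester, so that the methyl Grignard addition (step 6) and the reduction to the aldehyde (step 8) are chemoselective.

**Route**

Step 1
Reactants: 1 isobutyronitrile; 2 1,3-dibromopropane
Product: 3 5-bromo-2,2-dimethylpentanenitrile
Conditions: LDA, THF, −78 °C; added to 2 (3 equiv), −78 °C → rt
Reagents that add atoms: none
Why: SN2 alkylation of the lithiated tertiary nitrile with the dibromide in excess should stop at the monobromide, because the product has no α-hydrogen; no stereocentre is formed.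

Step 2
Reactants: 4 2-acetylbutyrolactone
Product: 5 (E)-1-(2-oxooxolan-3-ylidene)ethyl trifluoromethanesulfonate
Conditions: Tf2O, aq. Me4NOH, toluene, 0–5 °C
Reagents that add atoms: trifluoromethanesulfonic anhydride, O=S(=O)(OS(=O)(=O)C(F)(F)F)C(F)(F)F
Why: O-triflation of the β-keto lactone enolate under non-chelating conditions (tetraalkylammonium counter-ion) should go through the enolate whose oxygen points away from the lactone carbonyl, giving the (E)-enol triflate (OTf trans to the lactone C=O); the geometry is to be checked by NOE.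

Step 3
Reactants: 3 5-bromo-2,2-dimethylpentanenitrile; 5 (E)-enol triflate
Product: 7 (E)-2,2-dimethyl-6-(2-oxooxolan-3-ylidene)heptanenitrile, via (4-cyano-4-methylpentyl)zinc bromide 6 (not isolated)
Conditions: Zn dust (BrCH2CH2Br, TMSCl activation), LiCl, THF, 50 °C; then 5, PdCl2(dppf) (3 mol %), THF, rt → 45 °C
Reagents that add atoms: none
Why: LiCl-mediated zinc insertion (Knochel) tolerates the nitrile, and the Negishi sp3–sp2 coupling of the activated β-triflyloxy enoate should form C1–C10 with retention of the alkene geometry.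

Step 4
Reactants: 7 (E)-alkylidene lactone
Product: 8 (E)-7-cyano-2-(2-hydroxyethyl)-N-methoxy-N,3,7-trimethyloct-2-enamide
Conditions: MeNHOMe·HCl, Me3Al, CH2Cl2, 0 °C → rt
Reagents that add atoms: N,O-dimethylhydroxylamine hydrochloride, CNOC.Cl
Why: Weinreb aminolysis of the lactone by the aluminium amide opens the ring at the acyl carbon and should leave the hindered tertiary nitrile and the alkene geometry untouched.

Step 5
Reactants: 8 hydroxy Weinreb amide
Product: 9 (E)-2-[2-(tert-butyldimethylsilyloxy)ethyl]-7-cyano-N-methoxy-N,3,7-trimethyloct-2-enamide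
Conditions: TBSCl, imidazole, DMF, 0 °C → rt (crude 8 used at once)
Reagents that add atoms: tert-butyldimethylsilyl chloride, CC(C)(C)[Si](C)(C)Cl
Why: Silylation of the primary alcohol right after ring opening prevents relactonisation and protects C12–O through to step 14.

Step 6
Reactants: 9 silyl ether Weinreb amide
Product: 10 (E)-7-[2-(tert-butyldimethylsilyloxy)ethyl]-2,2,6-trimethyl-8-oxonon-6-enenitrile
Conditions: MeMgBr, THF, 0 °C → rt
Reagents that add atoms: methylmagnesium bromide, C[Mg]Br
Why: Grignard addition to the Weinreb amide stops at the chelated tetrahedral intermediate and gives the methyl ketone (C8 with its methyl), while the α-quaternary nitrile is inert to MeMgBr at this temperature.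

Step 7
Reactants: 10 methyl ketone
Product: 11 (E)-7-[2-(tert-butyldimethylsilyloxy)ethyl]-2,2,6,8-tetramethylnona-6,8-dienenitrile
Conditions: Ph3PCH3Br, KOt-Bu, THF, 0 → 50 °C
Reagents that add atoms: methyltriphenylphosphonium bromide, C[P+](c1ccccc1)(c1ccccc1)c1ccccc1.[Br-]
Why: Wittig methylenation of the methyl ketone installs C7 and completes the tetrasubstituted (E)-diene; the non-stabilised ylide tolerates the nitrile and the silyl ether.

Step 8
Reactants: 11 diene nitrile
Product: 12 (E)-7-[2-(tert-butyldimethylsilyloxy)ethyl]-2,2,6,8-tetramethylnona-6,8-dienal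
Conditions: DIBAL-H, CH2Cl2, −78 → −40 °C; aq. Rochelle salt, then aq. tartaric acid, 0 °C
Reagents that add atoms: water, O
Why: DIBAL-H adds once to the α-quaternary nitrile to give an aluminium aldimine that is hydrolysed to the aldehyde on work-up; the diene and the silyl ether are inert.

Step 9
Reactants: 13 (S)-4-benzyloxazolidin-2-one
Product: 14 (S)-4-benzyl-3-(2-bromoacetyl)oxazolidin-2-one
Conditions: n-BuLi, THF, −78 °C; BrCH2COBr, −78 → 0 °C
Reagents that add atoms: bromoacetyl bromide, BrCC(Br)=O
Why: N-acylation of the lithiated oxazolidinone with the acid bromide; the auxiliary stereocentre is not touched.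

Step 10
Reactants: 14 bromoacetyl imide
Product: 15 diethyl {2-[(S)-4-benzyl-2-oxooxazolidin-3-yl]-2-oxoethyl}phosphonate
Conditions: P(OEt)3, neat, 90 °C
Reagents that add atoms: triethyl phosphite, CCOP(OCC)OCC
Why: Michaelis–Arbuzov reaction of the α-bromo imide gives the phosphonate and volatile bromoethane.

Step 11
Reactants: 12 dienal; 15 imide phosphonate
Product: 16 (S)-4-benzyl-3-[(2E,8E)-9-[2-(tert-butyldimethylsilyloxy)ethyl]-4,4,8,10-tetramethylundeca-2,8,10-trienoyl]oxazolidin-2-one
Conditions: LiCl, i-Pr2NEt, MeCN, rt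
Reagents that add atoms: none
Why: Horner–Wadsworth–Emmons olefination under Masamune–Roush conditions should give the (E)-enoyl imide (C5=C6) from the non-enolisable neopentyl aldehyde, the mild base leaving the imide intact.

Step 12
Reactants: 16 trienimide
Product: 17 (S)-4-benzyl-3-{(1S,4aS,8aS)-4-[2-(tert-butyldimethylsilyloxy)ethyl]-3,4a,8,8-tetramethyl-1,2,4a,5,6,7,8,8a-octahydronaphthalene-1-carbonyl}oxazolidin-2-one
Conditions: Me2AlCl (1.8–2 equiv), CH2Cl2, −30 °C → rt
Reagents that add atoms: none
Why: Excess Me2AlCl forms the cationic two-point aluminium chelate of the two imide carbonyls, which locks the enoyl unit s-cis and lowers its LUMO, and the diene C7=C8–C9=C10 then adds across C5=C6 in a concerted, asynchronous [4+2] cycloaddition that forms C6–C7 and C5–C10 suprafacially on both partners. The closest known reaction type is the dialkylaluminium chloride-promoted intramolecular Diels–Alder reaction of (E)-2,7,9-decatrienoyl oxazolidinones to trans-fused octalins, the difference being the fully substituted diene terminus C10, which here has to become a quaternary carbon. Ring B (C5–C6–C7–C8=C9–C10) is the six-membered cycloadduct ring itself, and ring A (C1–C4, C5, C10) closes in the same event as a fused six-membered ring, because the four-carbon tether C1–C4 joins diene and dienophile and the C5–C10 bond completes it through a chair-like tether. C5 and C10 are set relative to each other by the endo transition state (imide carbonyl under the diene, tether anti), which puts H-5 and the inside C10 methyl on opposite faces and so gives the trans fusion, while C6 follows from the (E)-geometry of C5=C6 (acyl cis to H-5) and is erased in step 14. The absolute sense comes from the (S)-benzyl group, which covers the Cα-re face of the chelated s-cis enoyl unit so that C7 bonds to the si face of C6, leading to (5S,10S). The step needs facial selectivity, endo selectivity and a reactive s-cis diene: the first two rest on the chelated auxiliary and the Lewis acid, the third on the (8E)-geometry that keeps the tether outside and on the C4 gem-dimethyl group that favours folding, whereas the inside C10 methyl is expected to slow the reaction and is the reason for the temperature ramp.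

Step 13
Reactants: 17 cycloadduct imide
Product: 18 (1S,4aS,8aS)-4-[2-(tert-butyldimethylsilyloxy)ethyl]-3,4a,8,8-tetramethyl-1,2,4a,5,6,7,8,8a-octahydronaphthalene-1-carboxylic acid
Conditions: LiOH, H2O2, THF/H2O, 0 °C → rt; aq. Na2SO3; then 1 M HCl to pH 4
Reagents that add atoms: hydrogen peroxide, OO
Why: Lithium hydroperoxide (Evans cleavage) attacks the exocyclic imide carbonyl and releases the acid and the auxiliary; quenching with sulfite before acidification keeps the peracid from epoxidising C8=C9, and C5 and C10 cannot epimerise.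

Step 14
Reactants: 18 C6 carboxylic acid
Product: 20 tert-butyldimethyl{2-[(4aS,8aS)-2,5,5,8a-tetramethyl-3,4,4a,5,6,7,8,8a-octahydronaphthalen-1-yl]ethoxy}silane, via Barton ester 19 (not isolated)
Conditions: N-hydroxypyridine-2-thione, DCC, DMAP (cat.), CH2Cl2, rt, dark; then t-BuSH, hν (tungsten lamp), rt
Reagents that add atoms: none
Why: Barton reductive decarboxylation: the thiohydroxamate ester fragments under light to the secondary C6 radical, which takes hydrogen from the thiol, so the activating group is replaced by H without touching C8=C9, C5 or C10.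

Step 15
Reactants: 20 silyl ether
Product: 21 2-[(4aS,8aS)-2,5,5,8a-tetramethyl-3,4,4a,5,6,7,8,8a-octahydronaphthalen-1-yl]ethanol
Conditions: TBAF, THF, rt
Reagents that add atoms: none
Why: Fluoride desilylation under basic conditions avoids the acid-promoted cyclisation of the homoallylic alcohol onto C8=C9.

Step 16
Reactants: 21 homoallylic alcohol
Product: 22 (4aS,8aS)-1-(2-iodoethyl)-2,5,5,8a-tetramethyl-3,4,4a,5,6,7,8,8a-octahydronaphthalene
Conditions: I2, PPh3, imidazole, CH2Cl2, 0 °C → rt
Reagents that add atoms: iodine, II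
Why: Appel-type (Garegg–Samuelsson) iodination converts the primary alcohol to the iodide by SN2 displacement of the oxyphosphonium ion under neutral conditions.

Step 17
Reactants: 22 primary iodide
Product: 23 (4aS,8aS)-1-(but-3-yn-1-yl)-2,5,5,8a-tetramethyl-3,4,4a,5,6,7,8,8a-octahydronaphthalene
Conditions: lithium acetylide–ethylenediamine complex, DMSO, 15 °C → rt
Reagents that add atoms: lithium acetylide ethylenediamine complex, [Li]C#C.NCCN
Why: SN2 alkylation of lithium acetylide by the primary iodide in DMSO forms C12–C13, the dipolar aprotic solvent favouring substitution over elimination.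

Step 18
Reactants: 23 terminal alkyne
Product: 25 (4aS,8aS)-1-[(E)-4-iodo-3-methylbut-3-en-1-yl]-2,5,5,8a-tetramethyl-3,4,4a,5,6,7,8,8a-octahydronaphthalene, via dimethyl(alkenyl)alane 24 (not isolated)
Conditions: Me3Al, Cp2ZrCl2 (0.3 equiv), CH2Cl2, 0 °C → rt; then I2, THF, −30 → 0 °C
Reagents that add atoms: trimethylaluminium, C[Al](C)C; iodine, II
Why: Negishi zirconium-catalysed carboalumination adds methyl and aluminium syn across the terminal alkyne (methyl to C13, aluminium to C14), and iodinolysis with retention gives the (E)-trisubstituted alkenyl iodide.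

Step 19
Reactants: 26 methyl (S)-3-hydroxy-2-methylpropanoate
Product: 27 methyl (S)-3-(tert-butyldimethylsilyloxy)-2-methylpropanoate
Conditions: TBSCl, imidazole, CH2Cl2, 0 °C → rt
Reagents that add atoms: tert-butyldimethylsilyl chloride, CC(C)(C)[Si](C)(C)Cl
Why: Standard silylation of the primary alcohol; the stereocentre (the later C17) comes from the chiral pool and is not involved.

Step 20
Reactants: 27 silylated Roche ester
Product: 28 (S)-3-(tert-butyldimethylsilyloxy)-2-methylpropanal
Conditions: DIBAL-H (1.1 equiv), CH2Cl2, −78 °C; aq. Rochelle salt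
Reagents that add atoms: none
Why: Low-temperature DIBAL-H reduction stops at the aluminium hemiacetal and gives the aldehyde on work-up with the α-stereocentre retained; the aldehyde is used at once.

Step 21
Reactants: 28 α-methyl aldehyde
Product: 29 (R)-tert-butyldimethyl[(2-methylbut-3-yn-1-yl)oxy]silane
Conditions: dimethyl (1-diazo-2-oxopropyl)phosphonate, K2CO3, MeOH, 0 °C → rt
Reagents that add atoms: dimethyl (1-diazo-2-oxopropyl)phosphonate, COP(=O)(OC)C(=[N+]=[N-])C(C)=O
Why: Ohira–Bestmann (Seyferth–Gilbert) homologation converts the aldehyde into the terminal alkyne under mild carbonate conditions that should leave the α-stereocentre intact; the descriptor changes to R only because the priorities change.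

Step 22
Reactants: 29 alkyne
Product: 30 tert-butyldimethyl{[(R,E)-2-methyl-4-(4,4,5,5-tetramethyl-1,3,2-dioxaborolan-2-yl)but-3-en-1-yl]oxy}silane
Conditions: pinacolborane, Cp2Zr(H)Cl (10 mol %), Et3N (10 mol %), neat, 60 °C
Reagents that add atoms: pinacolborane, CC1(C)OBOC1(C)C
Why: Zirconium-catalysed hydroboration of the terminal alkyne is a syn, anti-Markovnikov addition and should give the (E)-alkenylboronate only.

Step 23
Reactants: 25 alkenyl iodide; 30 alkenylboronate
Product: 31 tert-butyl{[(2R,3E,5E)-2,6-dimethyl-8-[(4aS,8aS)-2,5,5,8a-tetramethyl-3,4,4a,5,6,7,8,8a-octahydronaphthalen-1-yl]octa-3,5-dien-1-yl]oxy}dimethylsilane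
Conditions: PdCl2(dppf)·CH2Cl2 (5 mol %), aq. K3PO4, THF, rt → 40 °C
Reagents that add atoms: none
Why: Suzuki–Miyaura coupling forms C14–C15 with retention of both alkene geometries, giving the (13E,15E)-diene.

Step 24
Reactants: 31 silyl ether
Product: 32 (2R,3E,5E)-2,6-dimethyl-8-[(4aS,8aS)-2,5,5,8a-tetramethyl-3,4,4a,5,6,7,8,8a-octahydronaphthalen-1-yl]octa-3,5-dien-1-ol
Conditions: TBAF, THF, 0 °C → rt
Reagents that add atoms: none
Why: Fluoride desilylation frees the primary alcohol without acid, so the diene and C8=C9 are not touched.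

Step 25
Reactants: 32 primary alcohol
Product: 33 (2R,3E,5E)-2,6-dimethyl-8-[(4aS,8aS)-2,5,5,8a-tetramethyl-3,4,4a,5,6,7,8,8a-octahydronaphthalen-1-yl]octa-3,5-dienal
Conditions: Dess–Martin periodinane, NaHCO3, CH2Cl2, 0 °C (aldehyde used at once)
Reagents that add atoms: none
Why: Buffered Dess–Martin oxidation is near neutral, which should preserve the C17 configuration and keep the alkene out of conjugation.

Step 26
Reactants: 33 aldehyde
Product: 34 (2R,3E,5E)-2,6-dimethyl-8-[(4aS,8aS)-2,5,5,8a-tetramethyl-3,4,4a,5,6,7,8,8a-octahydronaphthalen-1-yl]octa-3,5-dienoic acid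
Conditions: NaClO2, NaH2PO4, 2-methyl-2-butene (excess), t-BuOH/H2O, 0 °C
Reagents that add atoms: sodium chlorite, [Na+].[O-]Cl=O
Why: Pinnick oxidation at buffered, mildly acidic pH oxidises the aldehyde without enolisation, and the alkene scavenger takes up hypochlorous acid before it can attack the diene or C8=C9.

Step 27
Reactants: 34 carboxylic acid
Product: 35 methyl (2R,3E,5E)-2,6-dimethyl-8-[(4aS,8aS)-2,5,5,8a-tetramethyl-3,4,4a,5,6,7,8,8a-octahydronaphthalen-1-yl]octa-3,5-dienoate
Conditions: TMSCHN2, toluene/MeOH, 0 °C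
Reagents that add atoms: (trimethylsilyl)diazomethane, C[Si](C)(C)C=[N+]=[N-]
Why: Methylation of the acid with diazomethane generated from TMSCHN2 and methanol is base-free, so the C17 stereocentre and the deconjugated diene are kept.

**Compound list**
1 | isobutyronitrile | CC(C)C#N | starting material
2 | 1,3-dibromopropane | BrCCCBr | starting material
3 | 5-bromo-2,2-dimethylpentanenitrile | N#CC(C)(C)CCCBr | intermediate
4 | 2-acetylbutyrolactone | CC(=O)C1CCOC1=O | starting material
5 | (E)-1-(2-oxooxolan-3-ylidene)ethyl trifluoromethanesulfonate | C/C(OS(=O)(=O)C(F)(F)F)=C1\C(=O)OCC1 | intermediate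
6 | (4-cyano-4-methylpentyl)zinc bromide | N#CC(C)(C)CCC[Zn]Br | intermediate
7 | (E)-2,2-dimethyl-6-(2-oxooxolan-3-ylidene)heptanenitrile | N#CC(C)(C)CCC/C(C)=C1\CCOC1=O | intermediate
8 | (E)-7-cyano-2-(2-hydroxyethyl)-N-methoxy-N,3,7-trimethyloct-2-enamide | N#CC(C)(C)CCC/C(C)=C(\CCO)C(=O)N(C)OC | intermediate
9 | (E)-2-[2-(tert-butyldimethylsilyloxy)ethyl]-7-cyano-N-methoxy-N,3,7-trimethyloct-2-enamide | N#CC(C)(C)CCC/C(C)=C(\CCO[Si](C)(C)C(C)(C)C)C(=O)N(C)OC | intermediate
10 | (E)-7-[2-(tert-butyldimethylsilyloxy)ethyl]-2,2,6-trimethyl-8-oxonon-6-enenitrile | N#CC(C)(C)CCC/C(C)=C(\CCO[Si](C)(C)C(C)(C)C)C(C)=O | intermediate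
11 | (E)-7-[2-(tert-butyldimethylsilyloxy)ethyl]-2,2,6,8-tetramethylnona-6,8-dienenitrile | N#CC(C)(C)CCC/C(C)=C(\CCO[Si](C)(C)C(C)(C)C)C(C)=C | intermediate
12 | (E)-7-[2-(tert-butyldimethylsilyloxy)ethyl]-2,2,6,8-tetramethylnona-6,8-dienal | O=CC(C)(C)CCC/C(C)=C(\CCO[Si](C)(C)C(C)(C)C)C(C)=C | intermediate
13 | (S)-4-benzyloxazolidin-2-one | O=C1N[C@@H](Cc2ccccc2)CO1 | starting material
14 | (S)-4-benzyl-3-(2-bromoacetyl)oxazolidin-2-one | O=C1OC[C@H](Cc2ccccc2)N1C(=O)CBr | intermediate
15 | diethyl {2-[(S)-4-benzyl-2-oxooxazolidin-3-yl]-2-oxoethyl}phosphonate | O=C1OC[C@H](Cc2ccccc2)N1C(=O)CP(=O)(OCC)OCC | intermediate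
16 | (S)-4-benzyl-3-[(2E,8E)-9-[2-(tert-butyldimethylsilyloxy)ethyl]-4,4,8,10-tetramethylundeca-2,8,10-trienoyl]oxazolidin-2-one | O=C1OC[C@H](Cc2ccccc2)N1C(=O)/C=C/C(C)(C)CCC/C(C)=C(\CCO[Si](C)(C)C(C)(C)C)C(C)=C | intermediate
17 | (S)-4-benzyl-3-{(1S,4aS,8aS)-4-[2-(tert-butyldimethylsilyloxy)ethyl]-3,4a,8,8-tetramethyl-1,2,4a,5,6,7,8,8a-octahydronaphthalene-1-carbonyl}oxazolidin-2-one | CC(C)(C)[Si](C)(C)OCCC1=C(C)C[C@H](C(=O)N3C(=O)OC[C@@H]3Cc4ccccc4)[C@H]2C(C)(C)CCC[C@]12C | intermediate
18 | (1S,4aS,8aS)-4-[2-(tert-butyldimethylsilyloxy)ethyl]-3,4a,8,8-tetramethyl-1,2,4a,5,6,7,8,8a-octahydronaphthalene-1-carboxylic acid | CC(C)(C)[Si](C)(C)OCCC1=C(C)C[C@H](C(=O)O)[C@H]2C(C)(C)CCC[C@]12C | intermediate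
19 | 2-thioxopyridin-1(2H)-yl ester of acid 18 (Barton ester) | CC(C)(C)[Si](C)(C)OCCC1=C(C)C[C@H](C(=O)On3ccccc3=S)[C@H]2C(C)(C)CCC[C@]12C | intermediate
20 | tert-butyldimethyl{2-[(4aS,8aS)-2,5,5,8a-tetramethyl-3,4,4a,5,6,7,8,8a-octahydronaphthalen-1-yl]ethoxy}silane | CC(C)(C)[Si](C)(C)OCCC1=C(C)CC[C@H]2C(C)(C)CCC[C@]12C | intermediate
21 | 2-[(4aS,8aS)-2,5,5,8a-tetramethyl-3,4,4a,5,6,7,8,8a-octahydronaphthalen-1-yl]ethanol | OCCC1=C(C)CC[C@H]2C(C)(C)CCC[C@]12C | intermediate
22 | (4aS,8aS)-1-(2-iodoethyl)-2,5,5,8a-tetramethyl-3,4,4a,5,6,7,8,8a-octahydronaphthalene | ICCC1=C(C)CC[C@H]2C(C)(C)CCC[C@]12C | intermediate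
23 | (4aS,8aS)-1-(but-3-yn-1-yl)-2,5,5,8a-tetramethyl-3,4,4a,5,6,7,8,8a-octahydronaphthalene | C#CCCC1=C(C)CC[C@H]2C(C)(C)CCC[C@]12C | intermediate
24 | dimethyl{(E)-2-methyl-4-[(4aS,8aS)-2,5,5,8a-tetramethyl-3,4,4a,5,6,7,8,8a-octahydronaphthalen-1-yl]but-1-en-1-yl}alane | C[Al](C)/C=C(\C)CCC1=C(C)CC[C@H]2C(C)(C)CCC[C@]12C | intermediate
25 | (4aS,8aS)-1-[(E)-4-iodo-3-methylbut-3-en-1-yl]-2,5,5,8a-tetramethyl-3,4,4a,5,6,7,8,8a-octahydronaphthalene | I/C=C(\C)CCC1=C(C)CC[C@H]2C(C)(C)CCC[C@]12C | intermediate
26 | methyl (S)-3-hydroxy-2-methylpropanoate | COC(=O)[C@@H](C)CO | starting material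
27 | methyl (S)-3-(tert-butyldimethylsilyloxy)-2-methylpropanoate | COC(=O)[C@@H](C)CO[Si](C)(C)C(C)(C)C | intermediate
28 | (S)-3-(tert-butyldimethylsilyloxy)-2-methylpropanal | O=C[C@@H](C)CO[Si](C)(C)C(C)(C)C | intermediate
29 | (R)-tert-butyldimethyl[(2-methylbut-3-yn-1-yl)oxy]silane | C#C[C@@H](C)CO[Si](C)(C)C(C)(C)C | intermediate
30 | tert-butyldimethyl{[(R,E)-2-methyl-4-(4,4,5,5-tetramethyl-1,3,2-dioxaborolan-2-yl)but-3-en-1-yl]oxy}silane | CC(C)(C)[Si](C)(C)OC[C@H](C)/C=C/B1OC(C)(C)C(C)(C)O1 | intermediate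
31 | tert-butyl{[(2R,3E,5E)-2,6-dimethyl-8-[(4aS,8aS)-2,5,5,8a-tetramethyl-3,4,4a,5,6,7,8,8a-octahydronaphthalen-1-yl]octa-3,5-dien-1-yl]oxy}dimethylsilane | CC(C)(C)[Si](C)(C)OC[C@H](C)/C=C/C=C(\C)CCC1=C(C)CC[C@H]2C(C)(C)CCC[C@]12C | intermediate
32 | (2R,3E,5E)-2,6-dimethyl-8-[(4aS,8aS)-2,5,5,8a-tetramethyl-3,4,4a,5,6,7,8,8a-octahydronaphthalen-1-yl]octa-3,5-dien-1-ol | OC[C@H](C)/C=C/C=C(\C)CCC1=C(C)CC[C@H]2C(C)(C)CCC[C@]12C | intermediate
33 | (2R,3E,5E)-2,6-dimethyl-8-[(4aS,8aS)-2,5,5,8a-tetramethyl-3,4,4a,5,6,7,8,8a-octahydronaphthalen-1-yl]octa-3,5-dienal | O=C[C@H](C)/C=C/C=C(\C)CCC1=C(C)CC[C@H]2C(C)(C)CCC[C@]12C | intermediate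
34 | (2R,3E,5E)-2,6-dimethyl-8-[(4aS,8aS)-2,5,5,8a-tetramethyl-3,4,4a,5,6,7,8,8a-octahydronaphthalen-1-yl]octa-3,5-dienoic acid | OC(=O)[C@H](C)/C=C/C=C(\C)CCC1=C(C)CC[C@H]2C(C)(C)CCC[C@]12C | intermediate
35 | methyl (2R,3E,5E)-2,6-dimethyl-8-[(4aS,8aS)-2,5,5,8a-tetramethyl-3,4,4a,5,6,7,8,8a-octahydronaphthalen-1-yl]octa-3,5-dienoate | COC(=O)[C@H](C)/C=C/C=C(\C)CCC1=C(C)CC[C@H]2C(C)(C)CCC[C@]12C | target

**Step count**
Total: 27 steps. Longest linear sequence: 20 steps (1, 3–8, 11–18, 23–27).

**Steps most likely to fail, each with a fallback**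

Step 12 (key step). The cycloaddition may stall because the inside C10 methyl disfavours the s-cis diene conformer and the C5–C10 bond must form between two congested carbons. The Lewis acid may also trigger cationic isomerisation of the electron-rich diene, or the exo (cis-fused) or wrong-face pathway may compete. The fallback sets out from aldehyde 12 and changes the activation from a chelated imide to an iminium ion. Wittig homologation of 12 with (triphenylphosphoranylidene)acetaldehyde (toluene, 90 °C) should give (2E,8E)-9-[2-(tert-butyldimethylsilyloxy)ethyl]-4,4,8,10-tetramethylundeca-2,8,10-trienal F1. An imidazolidinone salt (MacMillan-type organocatalyst, chosen so that the Cα-re face of the iminium ion is shielded) would then promote the intramolecular Diels–Alder reaction to (1S,4aS,8aS)-4-[2-(tert-butyldimethylsilyloxy)ethyl]-3,4a,8,8-tetramethyl-1,2,4a,5,6,7,8,8a-octahydronaphthalene-1-carbaldehyde F2. The absolute sense would be checked by correlation at alcohol 21. Decarbonylation of the C6 aldehyde with stoichiometric RhCl(PPh3)3 (Tsuji–Wilkinson, toluene, reflux) brings the material back to the route at 20, so that steps 11, 13 and 14 are not needed.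

Step 2. The enolate triflation may give poor E/Z control, and the (Z)-triflate would put the tether inside the diene, where no cycloaddition is possible. The fallback sets out from bromide 3 and takes the alkene geometry from a stereospecific syn addition to an alkyne. Alkylation of the dianion of but-3-yn-1-ol (n-BuLi, THF/DMPU) with 3 should give 9-hydroxy-2,2-dimethylnon-6-ynenitrile F3. Hydroxyl-directed iron-catalysed syn-methylmagnesiation (MeMgBr, Fe(acac)3, THF) places methyl on the distal and magnesium on the proximal alkyne carbon, and an iodine quench should give (E)-9-hydroxy-7-iodo-2,2,6-trimethylnon-6-enenitrile F4. Suzuki coupling with isopropenylboronic acid pinacol ester (Pd(PPh3)4, aq. K3PO4) would lead to (E)-7-(2-hydroxyethyl)-2,2,6,8-tetramethylnona-6,8-dienenitrile F5. Silylation (TBSCl, imidazole) returns to the route at 11; steps 2 to 7 fall away.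

Step 13. Hydroperoxide may attack the carbamate carbonyl of the auxiliary (ring opening) or react too slowly, because the exocyclic acyl carbon is screened by C5 and the two quaternary carbons C4 and C10. The fallback sets out from 17 and removes the auxiliary reductively. LiBH4 (Et2O, 1 equiv H2O, 0 °C) should give [(1S,4aS,8aS)-4-[2-(tert-butyldimethylsilyloxy)ethyl]-3,4a,8,8-tetramethyl-1,2,4a,5,6,7,8,8a-octahydronaphthalen-1-yl]methanol F6. Dess–Martin oxidation gives the C6 aldehyde F2 (the same aldehyde as in the fallback for step 12), and rhodium-mediated decarbonylation as above returns to the route at 20, replacing steps 13 and 14.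

**Further compounds**
F1 | step 12 | (2E,8E)-9-[2-(tert-butyldimethylsilyloxy)ethyl]-4,4,8,10-tetramethylundeca-2,8,10-trienal | O=C/C=C/C(C)(C)CCC/C(C)=C(\CCO[Si](C)(C)C(C)(C)C)C(C)=C
F2 | step 12 | (1S,4aS,8aS)-4-[2-(tert-butyldimethylsilyloxy)ethyl]-3,4a,8,8-tetramethyl-1,2,4a,5,6,7,8,8a-octahydronaphthalene-1-carbaldehyde | CC(C)(C)[Si](C)(C)OCCC1=C(C)C[C@H](C=O)[C@H]2C(C)(C)CCC[C@]12C
F3 | step 2 | 9-hydroxy-2,2-dimethylnon-6-ynenitrile | N#CC(C)(C)CCCC#CCCO
F4 | step 2 | (E)-9-hydroxy-7-iodo-2,2,6-trimethylnon-6-enenitrile | N#CC(C)(C)CCC/C(C)=C(/I)CCO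
F5 | step 2 | (E)-7-(2-hydroxyethyl)-2,2,6,8-tetramethylnona-6,8-dienenitrile | N#CC(C)(C)CCC/C(C)=C(\CCO)C(C)=C
F6 | step 13 | [(1S,4aS,8aS)-4-[2-(tert-butyldimethylsilyloxy)ethyl]-3,4a,8,8-tetramethyl-1,2,4a,5,6,7,8,8a-octahydronaphthalen-1-yl]methanol | CC(C)(C)[Si](C)(C)OCCC1=C(C)C[C@H](CO)[C@H]2C(C)(C)CCC[C@]12C
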